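**Retrosynthetic overview**

1. Numbering used throughout: ring C1 (CH–O-isovaleryl), C2 (C=O), C3 (CMe) and C4 (CH) of the ring epoxide, C5 (CH2), C6 (CH carrying the chain); chain C7 (spiro-epoxide carbon), C8 (its CH2), C9 (C=O), C10=C11 (E), C12 (CMe2OH).
2. The plan rests on C9, a ketone carbon whose only neighbours are two alkenyl-type carbons (C7, once the spiro-epoxide is taken back to C7=C8, and C10 of the E alkene). C9 is therefore disconnected as carbon monoxide, and C7–C9 and C9–C10 are made together by carbonylative Stille coupling of a C7 enol triflate with a C10 (E)-alkenylstannane.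
3. After the coupling, the C9 ketone is reduced to the (9S) carbinol, which serves as a temporary handle for a matched Sharpless epoxidation of C7=C8 to the (7R) spiro-epoxide; desilylation and double Dess–Martin oxidation (C2 and C9) finish the target.
4. Before the coupling, the triflate is traced to (R)-carvone, whose stereocentre becomes C6: trans α′-hydroxylation (C1) and isovalerylation, Luche reduction (C2), hydroxyl-directed epoxidation (C3–C4), silylation, ozonolysis of the isopropenyl group to the C7 acetyl group, kinetic enol triflation. The stannane comes from hydrostannation of 2-methylbut-3-yn-2-ol.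
5. Ring order: the carbocycle is carried in from carvone, the C3–C4 oxirane is closed in step 5 and the C7–C8 spiro-oxirane in step 12.

Key step: step 10

**Route**

Step 1
Reactants: 1 (R)-carvone
Product: 3 carvone trimethylsilyl dienol ether (C1=C2(OSiMe3)–C3(Me)=C4), via lithium dienolate 2 (not isolated)
Conditions: LiN(iPr)2 (LDA), THF, −78 °C; then Me3SiCl, −78 °C → 0 °C
Reagents that add atoms: chlorotrimethylsilane, C[Si](C)(C)Cl; lithium diisopropylamide (lithium of 2 only), [Li]N(C(C)C)C(C)C
Why: Kinetic α′-deprotonation of the enone at C1 and O-silylation of the cross-conjugated dienolate is the standard first half of a Rubottom oxidation; no stereocentre is formed and C6 is untouched.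

Step 2
Reactants: 3 carvone trimethylsilyl dienol ether
Product: 5 trans-6-hydroxycarvone (C1–OH trans to the C6 isopropenyl group), via α-trimethylsilyloxy ketone 4 (not isolated)
Conditions: mCPBA (1.0 equiv), hexane/CH2Cl2, −15 °C → rt; then 1 M aq HCl (cat.), THF, 0 °C
Reagents that add atoms: mCPBA (3-chloroperbenzoic acid), OOC(=O)c1cccc(Cl)c1
Why: Rubottom oxidation, in which the peracid epoxidises the electron-rich silyl enol ether bond C1=C2 in preference to the isopropenyl and C3=C4 alkenes and from the face anti to the neighbouring C6 isopropenyl group, so that silyl migration and hydrolysis should give the trans α′-hydroxy enone (C1 set by substrate control).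

Step 3
Reactants: 5 trans-6-hydroxycarvone; 6 isovaleryl chloride
Product: 7 keto ester (C1 isovalerate of 5)
Conditions: pyridine, DMAP (cat.), CH2Cl2, 0 °C → rt
Reagents that add atoms: none
Why: DMAP-catalysed acylation of a secondary alcohol by an acid chloride; no stereocentre is changed, and the trans C1/C6 arrangement is also the thermodynamically preferred one.

Step 4
Reactants: 7 keto ester
Product: 8 allylic alcohol (C2–OH cis to the C6 isopropenyl group, trans to the C1 ester)
Conditions: NaBH4, CeCl3·7H2O, MeOH, −78 °C
Reagents that add atoms: none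
Why: Luche reduction gives 1,2-reduction of the enone, and axial hydride delivery to the half-chair with the C1 ester and C6 isopropenyl group both equatorial should place the new C2 hydroxyl equatorial (as in carvone to cis-carveol); the low temperature suppresses 1,2-acyl migration.

Step 5
Reactants: 8 allylic alcohol
Product: 9 epoxy alcohol (C3–C4 oxirane on the face of the C2 hydroxyl)
Conditions: VO(acac)2 (cat.), t-BuOOH, CH2Cl2, 0 °C → rt
Reagents that add atoms: tert-butyl hydroperoxide, CC(C)(C)OO
Why: Vanadium-catalysed hydroxyl-directed epoxidation, in which the C2 hydroxyl delivers the oxidant to its own face of the allylic C3=C4 alkene (setting C3 and C4 cis to C2–O) while the bishomoallylic isopropenyl alkene is left alone.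

Step 6
Reactants: 9 epoxy alcohol
Product: 10 triethylsilyl ether (C2–OSiEt3)
Conditions: Et3SiCl, imidazole, DMAP (cat.), DMF, rt
Reagents that add atoms: chlorotriethylsilane, CC[Si](CC)(CC)Cl
Why: Standard silylation of a secondary alcohol; the triethylsilyl group is chosen because it can later be removed with buffered HF·pyridine in the presence of two epoxides and the neighbouring ester.

Step 7
Reactants: 10 triethylsilyl ether
Product: 12 methyl ketone (C6 acetyl group: C7=O, C8 methyl), via secondary ozonide 11 (not isolated)
Conditions: O3, CH2Cl2, −78 °C; then PPh3, −78 °C → rt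
Reagents that add atoms: ozone, [O-][O+]=O
Why: Ozonolysis with reductive work-up cleaves the only alkene left, and the neutral phosphine work-up avoids epimerisation at C6 and β-elimination of the C1 ester.

Step 8
Reactants: 12 methyl ketone
Product: 14 enol triflate (C6–C7(=C8H2)–OSO2CF3), via lithium enolate 13 (not isolated)
Conditions: LiN(iPr)2 (1.1 equiv), THF, −78 °C (ketone added to base); then Comins' reagent, −78 °C
Reagents that add atoms: Comins' reagent (N-(5-chloropyridin-2-yl)bis(trifluoromethanesulfonyl)imide), FC(F)(F)S(=O)(=O)N(c1ccc(Cl)cn1)S(=O)(=O)C(F)(F)F; lithium diisopropylamide (lithium of 13 only), [Li]N(C(C)C)C(C)C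
Why: Kinetic enolate formation and O-triflation, in which the methyl group is deprotonated much faster than the hindered C6 methine and the enolate is trapped at −78 °C, so that C6 should keep its configuration and the β-isovalerate is neither eliminated nor attacked.

Step 9
Reactants: 15 2-methylbut-3-yn-2-ol; 16 tributyltin hydride
Product: 17 (E)-2-methyl-4-(tributylstannyl)but-3-en-2-ol
Conditions: PdCl2(PPh3)2 (cat.), THF, 0 °C → rt
Reagents that add atoms: none
Why: Palladium-catalysed hydrostannation is a syn addition, and the bulky tertiary carbinol steers tin to the terminal carbon, so the (E)-β-stannyl alkene should be the main product.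

Step 10
Reactants: 14 enol triflate; 17 (E)-2-methyl-4-(tributylstannyl)but-3-en-2-ol; 18 carbon monoxide
Product: 19 cross-conjugated dienone (C7(=C8H2)–C9(=O)–C10H=C11H–C12Me2OH)
Conditions: Pd(PPh3)4 (5 mol %), LiCl (3 equiv), CO (3 atm), THF, 55 °C
Reagents that add atoms: none
Why: Zerovalent palladium inserts into the C7–O bond of the enol triflate, chloride replaces triflate, carbon monoxide inserts to give the C7 acylpalladium (bond C7–C9), and transmetalation from the alkenylstannane followed by reductive elimination forms C9–C10 with retention of the E geometry. The closest known reaction type is the carbonylative Stille coupling of enol triflates with alkenylstannanes to give divinyl ketones. No ring is closed and no stereocentre is created; C1, C2, C3, C4 and C6 are spectators under the neutral conditions. The selectivity needed is carbon monoxide insertion ahead of direct coupling, which is secured by the carbon monoxide pressure, LiCl, the moderate temperature and the slow transmetalation of the hindered 1,1-disubstituted alkenylpalladium. The tertiary C12 hydroxyl needs no protection, and the ester, silyl ether and epoxide do not react with the palladium intermediates.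

Step 11
Reactants: 19 cross-conjugated dienone
Product: 20 (9S)-dienol
Conditions: (R)-2-methyl-CBS-oxazaborolidine (0.5 equiv), catecholborane (3 equiv), toluene, −78 °C; MeOH, then pH 7 buffer
Reagents that add atoms: none
Why: Corey–Bakshi–Shibata reduction, in which the (R)-oxazaborolidine binds the ketone anti to the larger α-branched C7 alkenyl group and delivers hydride to the face that gives (9S), with 1,2-selectivity at −78 °C and extra borane to cover the free C12 hydroxyl.

Step 12
Reactants: 20 (9S)-dienol
Product: 21 (7R,9S)-epoxy alcohol (C7–C8 spiro-oxirane)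
Conditions: Ti(OiPr)4 (1.0 equiv), L-(+)-diisopropyl tartrate (1.2 equiv), t-BuOOH (2 equiv), 4 Å MS, CH2Cl2, −20 °C
Reagents that add atoms: tert-butyl hydroperoxide, CC(C)(C)OO
Why: Sharpless asymmetric epoxidation in its matched mode: with the L-(+)-tartrate the (9S) carbinol is the fast-reacting configuration for C7=C8 and the slow one for C10=C11, and oxygen is delivered to give the erythro (7R,9S) epoxy alcohol, the same sense that A1,2 strain favours for a 2-substituted secondary allylic alcohol.

Step 13
Reactants: 21 (7R,9S)-epoxy alcohol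
Product: 22 triol (C2–OH, C9–OH, C12–OH)
Conditions: HF·pyridine, pyridine, THF, 0 °C
Reagents that add atoms: none
Why: Fluoride-mediated cleavage of the triethylsilyl ether under buffered, slightly acidic conditions, which avoids Payne rearrangement of the C9 epoxy alcohol and acyl migration from C1 to C2 that a basic fluoride source could cause.

Step 14
Reactants: 22 triol
Product: 23 target CNP0292003.1
Conditions: Dess–Martin periodinane (3 equiv), pyridine, CH2Cl2, 0 °C → rt
Reagents that add atoms: none
Why: Dess–Martin oxidation converts the two secondary carbinols (C2 and C9) into ketones under buffered, non-epimerising conditions, while the tertiary C12 hydroxyl, both epoxides and the ester are inert.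

**Compound list**

1 | (R)-carvone, (5R)-2-methyl-5-(prop-1-en-2-yl)cyclohex-2-en-1-one | CC1=CC[C@H](CC1=O)C(C)=C | starting material
2 | lithium dienolate of carvone (kinetic α′ enolate, C1=C2(OLi) cross-conjugated with C3=C4) | C1=C(O[Li])C(C)=CC[C@H]1C(C)=C | intermediate
3 | carvone trimethylsilyl dienol ether, trimethyl{[(3R)-6-methyl-3-(prop-1-en-2-yl)cyclohexa-1,5-dien-1-yl]oxy}silane | C1=C(O[Si](C)(C)C)C(C)=CC[C@H]1C(C)=C | intermediate
4 | α-trimethylsilyloxy ketone, (5S,6S)-2-methyl-5-(prop-1-en-2-yl)-6-(trimethylsilyloxy)cyclohex-2-en-1-one | C[Si](C)(C)O[C@@H]1C(=O)C(C)=CC[C@H]1C(C)=C | intermediate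
5 | trans-6-hydroxycarvone, (5S,6S)-6-hydroxy-2-methyl-5-(prop-1-en-2-yl)cyclohex-2-en-1-one | O[C@@H]1C(=O)C(C)=CC[C@H]1C(C)=C | intermediate
6 | isovaleryl chloride (3-methylbutanoyl chloride) | CC(C)CC(Cl)=O | starting material
7 | keto ester, (1S,6S)-3-methyl-2-oxo-6-(prop-1-en-2-yl)cyclohex-3-en-1-yl 3-methylbutanoate | CC(C)CC(=O)O[C@@H]1C(=O)C(C)=CC[C@H]1C(C)=C | intermediate
8 | allylic alcohol, (1S,2S,6S)-2-hydroxy-3-methyl-6-(prop-1-en-2-yl)cyclohex-3-en-1-yl 3-methylbutanoate (C2–OH cis to C6 isopropenyl, trans to C1 ester) | CC(C)CC(=O)O[C@@H]1[C@@H](O)C(C)=CC[C@H]1C(C)=C | intermediate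
9 | epoxy alcohol: 8 with a C3–C4 oxirane (C2–OH, epoxide oxygen and C6 isopropenyl on one face, C1 ester on the other) | CC(C)CC(=O)O[C@@H]1[C@@H](O)[C@@]2(C)O[C@H]2C[C@H]1C(C)=C | intermediate
10 | triethylsilyl ether of 9 (C2–OSiEt3) | CC(C)CC(=O)O[C@@H]1[C@@H](O[Si](CC)(CC)CC)[C@@]2(C)O[C@H]2C[C@H]1C(C)=C | intermediate
11 | secondary ozonide of 10 (3-methyl-1,2,4-trioxolan-3-yl group on C6, both epimers at that carbon) | CC(C)CC(=O)O[C@@H]1[C@@H](O[Si](CC)(CC)CC)[C@@]2(C)O[C@H]2C[C@H]1C1(C)OCOO1 | intermediate
12 | methyl ketone: C6 acetyl (C7=O, C8 methyl), C1 isovalerate, C2–OSiEt3, C3–C4 epoxide | CC(C)CC(=O)O[C@@H]1[C@@H](O[Si](CC)(CC)CC)[C@@]2(C)O[C@H]2C[C@H]1C(C)=O | intermediate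
13 | lithium enolate of 12 (C7(OLi)=C8H2) | CC(C)CC(=O)O[C@@H]1[C@@H](O[Si](CC)(CC)CC)[C@@]2(C)O[C@H]2C[C@H]1C(=C)O[Li] | intermediate
14 | enol triflate: C6–C7(=C8H2)–OSO2CF3, C1 isovalerate, C2–OSiEt3, C3–C4 epoxide | CC(C)CC(=O)O[C@@H]1[C@@H](O[Si](CC)(CC)CC)[C@@]2(C)O[C@H]2C[C@H]1C(=C)OS(=O)(=O)C(F)(F)F | intermediate
15 | 2-methylbut-3-yn-2-ol | CC(C)(O)C#C | starting material
16 | tributyltin hydride (Bu3SnH) | CCCC[SnH](CCCC)CCCC | starting material
17 | (E)-2-methyl-4-(tributylstannyl)but-3-en-2-ol | CCCC[Sn](CCCC)(CCCC)/C=C/C(C)(C)O | intermediate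
18 | carbon monoxide | [C-]#[O+] | starting material
19 | cross-conjugated dienone: C6–C7(=C8H2)–C9(=O)–C10H=C11H–C12Me2OH (E), C1 isovalerate, C2–OSiEt3, C3–C4 epoxide | CC(C)CC(=O)O[C@@H]1[C@@H](O[Si](CC)(CC)CC)[C@@]2(C)O[C@H]2C[C@H]1C(=C)C(=O)/C=C/C(C)(C)O | intermediate
20 | (9S)-dienol: 19 with C9 reduced to the (S) carbinol | CC(C)CC(=O)O[C@@H]1[C@@H](O[Si](CC)(CC)CC)[C@@]2(C)O[C@H]2C[C@H]1C(=C)[C@@H](O)/C=C/C(C)(C)O | intermediate
21 | (7R,9S)-epoxy alcohol: 20 with the C7–C8 spiro-oxirane | CC(C)CC(=O)O[C@@H]1[C@@H](O[Si](CC)(CC)CC)[C@@]2(C)O[C@H]2C[C@H]1[C@]1([C@@H](O)/C=C/C(C)(C)O)CO1 | intermediate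
22 | triol: 21 without the silyl group (C2–OH, C9–OH, C12–OH) | CC(C)CC(=O)O[C@@H]1[C@@H](O)[C@@]2(C)O[C@H]2C[C@H]1[C@]1([C@@H](O)/C=C/C(C)(C)O)CO1 | intermediate
23 | target CNP0292003.1, (1S,3S,4S,6R,7R) in the route numbering | CC(C)CC(=O)O[C@@H]1C(=O)[C@@]2(C)O[C@H]2C[C@H]1[C@]1(C(=O)/C=C/C(C)(C)O)CO1 | target

**Step count and risks**

Total step count: 14. Longest linear sequence: 13 steps (steps 1–8 and 10–14 from (R)-carvone); the stannane branch is one step (step 9).

Steps most likely to fail:

1. Step 10 (key step). Transmetalation may overtake carbon monoxide insertion and give the non-carbonylated diene, or the stannane may be lost by protodestannylation before it couples. The fallback sets out from enol triflate 14 and brings C9 in as an aldehyde carbon instead of carbon monoxide. Cross-metathesis of 2-methylbut-3-en-2-ol with crotonaldehyde (second-generation Hoveyda–Grubbs catalyst, CH2Cl2, 40 °C) should give (E)-4-hydroxy-4-methylpent-2-enal F1. Nozaki–Hiyama–Kishi coupling of 14 with this aldehyde (CrCl2 in excess, NiCl2 cat., DMF, rt) should give the C9-epimeric divinyl carbinols F2. Oxidation of both epimers with MnO2 in CH2Cl2 returns to the route at dienone 19.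

2. Step 11. Facial discrimination may be poor because both groups on the ketone are alkenyl and the resident stereocentres may oppose the catalyst; conjugate reduction of the methylene enone may also compete. The fallback sets out from dienone 19. Luche reduction (NaBH4, CeCl3·7H2O, MeOH, −78 °C) should give 20 together with the (9R)-dienol F3. The mixture is submitted to the Sharpless conditions of step 12, which then act as a kinetic resolution: only 20 is matched for epoxidation of C7=C8. The unreacted F3 is separated and recycled to 19 with MnO2. The route is rejoined at epoxy alcohol 21.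

3. Step 12. Oxygen transfer to the hindered 1,1-disubstituted alkene may be slow, which would allow competing epoxidation of C10=C11 directed by either hydroxyl, or opening of the new 2,2-disubstituted epoxide by isopropoxide. The fallback sets out from dienone 19 and bypasses the C9 carbinol. Weitz–Scheffer nucleophilic epoxidation (t-BuOOH, DBU, CH2Cl2, 0 °C) should attack the unsubstituted C8 of the methylene enone much faster than C11, which is shielded by the CMe2OH group, and give the (7R) spiro-epoxy enone triethylsilyl ether F4. Here C7 is under substrate control from C6 only, so the C7 epimers would be separated by chromatography. HF·pyridine/pyridine then gives the C2 alcohol F5, and Dess–Martin oxidation of its C2 carbinol rejoins the route at target 23.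

**Further compounds**

F1 | step 10 | (E)-4-hydroxy-4-methylpent-2-enal | CC(C)(O)/C=C/C=O
F2 | step 10 | C9-epimeric divinyl carbinols (20 and its C9 epimer as a mixture) | CC(C)CC(=O)O[C@@H]1[C@@H](O[Si](CC)(CC)CC)[C@@]2(C)O[C@H]2C[C@H]1C(=C)C(O)/C=C/C(C)(C)O
F3 | step 11 | (9R)-dienol, the C9 epimer of 20 | CC(C)CC(=O)O[C@@H]1[C@@H](O[Si](CC)(CC)CC)[C@@]2(C)O[C@H]2C[C@H]1C(=C)[C@H](O)/C=C/C(C)(C)O
F4 | step 12 | (7R) spiro-epoxy enone, C2 triethylsilyl ether | CC(C)CC(=O)O[C@@H]1[C@@H](O[Si](CC)(CC)CC)[C@@]2(C)O[C@H]2C[C@H]1[C@]1(C(=O)/C=C/C(C)(C)O)CO1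
F5 | step 12 | (7R) spiro-epoxy enone, C2 alcohol | CC(C)CC(=O)O[C@@H]1[C@@H](O)[C@@]2(C)O[C@H]2C[C@H]1[C@]1(C(=O)/C=C/C(C)(C)O)CO1
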